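- In this stirred vessel the candidate steps have the gas dissolve and meet substrate to give target, and target turn into over-reaction product.

| setting | Friday's | flask |
|---|---|---|
| substrate | 0.10 M (in portions, 2) | 0.20 M (in portions, 2) |
| gas phase | 33 mM (held) | 33 mM (held) |
| remark | run made earlier; portions every 50 s | the portions of substrate follow each other after 50 s, the first at the start |
| time |  | 8.0 min |

- Friday's (time / min: over-reaction product / %, target / %): 0.667: 3.0, 2.1; 1.33: 8.7, 8.7; 2.00: 19.8, 9.9; 2.50: 26.3, 9.6

(readings scatter by 0.5 percentage points)

- at the start none of the gas is dissolved
- the analysis behind the earlier runs scatters by 0.5 percentage points, standard deviation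
- candidate steps: gas phase <-> dissolved gas; substrate + dissolved gas -> target; target -> over-reaction product

- amount of over-reaction product in percent of the substrate charged, at 50 s, 3.0 min and 8.0 min

- On Friday's run, the product curve reaches 3.0 % at 0.667 min. It meets the target curve at 1.33 min, where both read 8.7 %.
- Friday's target then bends over, reading 9.9 % at 2.00 min and 9.6 % at 2.50 min, with a scatter of 0.5 percentage points.
- On that top of Friday's curve, target is made as fast as it is used, which is the quasi-steady state. Dividing one rate by the other removes time and leaves a ratio.
- Call it ρ, the target-to-substrate ratio: target over substrate left, on the top of the target curve.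
- Friday's reading at 2.00 min has 70.3 % substrate left, so ρ reads 0.141.
- Once the whole charge is in, whatever is neither substrate nor target is product. So, with ρ held, product is the charge minus (1 + ρ) times the substrate left, all in percent.
- Friday's substrate falls from 82.6 % at 1.33 min to 64.1 % at 2.50 min. So a pseudo-first-order constant k_A reads 0.217 /min there.
- My reckoning for the flask, with twice Friday's substrate, keeps ρ and k_A at Friday's values and counts as if the whole charge stood unreacted at the last portion.
- That leaves 62.5 % substrate at 3.0 min, so product is 28.7 %. It leaves 21.2 % at 8.0 min, so product is 75.8 %.
- The point at 50 s lies before the top of Friday's target curve, so I leave the rule out of it. As a rough guess there I take Friday's reading of 3.0 %, made at 0.667 min.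
- The forecast says 3 %, 30 % and 75 %, and unlike my reckoning it expects “dissolved gas sags to about 80% of saturation”.

    gas phase ⇌ dissolved gas, rate k1*(csat - [dissolved gas]) (kL = 0.0580 /s)
    substrate + dissolved gas → target (k = 0.140 /M/s)
    target → over-reaction product (k = 0.0280 /s)

- The flask gives 2.60 %, 31.6 % and 78.2 %, so the forecast is right within the margin. At 8.00 min, target in the flask is made at 0.867 of the rate at which it is used. Substrate left at 8.00 min is 19 %. Friday's ρ of 0.141 turns that into 78.3 % product, and the flask stands at 78.2 %, with its own target over substrate at 0.174.

All runs were computed from invented constants; scatter was added.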